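The readings were generated by integration for substances that don't exist, and the scatter is random.

The ratio of partner to starting material charged is 2.50 in Sunday's flask and 6.00 in Monday's. Call this ratio the partner budget, partner charged per starting material charged.

the same everywhere: starting material 0.20 M
- south-east: partner 0.58 M; run made earlier
- south: partner 0.83 M; run made earlier
- Sunday's: partner 0.500 M; time 80 min
- Monday's: partner 1.20 M; time 80 min

| run | time / min | starting material / % | bis adduct / % | over-reaction product / % | first product / % | triple product / % |
|---|---|---|---|---|---|---|
| south-east | 4.00 | 16.5 | 23.1 | 7.6 | 35.4 | 18.3 |
| south-east | 10.0 | 4.7 | 21.1 | 10.3 | 18.1 | 44.3 |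
| south-east | 20.0 | 0.9 | 13.4 | 12.5 | 9.5 | 62.9 |
| south-east | 30.0 | 0.8 | 10.4 | 12.5 | 5.9 | 71.1 |
| south-east | 40.0 | 0.5 | 8.1 | 12.5 | 3.5 | 74.4 |
| south | 8.00 | 1.8 | 14.0 | 12.5 | 9.7 | 62.3 |
| south | 15.0 | 1.0 | 4.8 | 13.3 | 2.5 | 79.8 |
| south | 25.0 | 0 | 0.9 | 14.0 | 0 | 85.5 |
| south | 30.0 | 0.1 | 0 | 14.0 | 0 | 87.2 |
| south | 40.0 | 0 | 1.1 | 13.5 | 0 | 86.8 |

(each reading ± 0.5 percentage points)



* which of these there is most of at the end, counted by the starting material in it, Sunday's (triple product / first product / over-reaction product / bis adduct / starting material)
* which of these there is most of at the end, counted by the starting material in it, Monday's (triple product / first product / over-reaction product / bis adduct / starting material)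
* final amount of the leader among these, as a percentage of the starting material charged, in Sunday's
* final amount of the leader among these, as a percentage of the starting material charged, in Monday's

The runs show what a budget buys. Uptake is partner bound per starting material charged, counted as one for first product, two for bis adduct, 3 for triple product and two for over-reaction product. The south-east run stands at 2.50 at 20.0 min, and the south run at 2.50 at 8.00 min. Their triple product reads 62.9% and 62.3%, their bis adduct 13.4% and 14.0%. So the mixture reads as a function of uptake, not of the clock, as expected if each step takes one partner at first order in it. Sunday's budget matches that uptake, so this reckoning, if the flask takes up its budget, puts triple product near 62.6%.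

One objection is the count for over-reaction product. At one partner, the south-east reading counts 2.38, and Sunday's budget then matches the reading at 30.0 min, with triple product 71.1%. But in the south run over-reaction product rises from 12.5% to 14.0% between 8.00 min and 25.0 min, with starting material at 1.8% and first product falling from 9.7%. It is therefore read as made from first product, which makes two partners.

The other objection is that partner slows as it dwindles. The uptake of the south-east run gains 0.362 from 10.0 min to 20.0 min, but 0.150 from 20.0 min to 30.0 min. Sunday's 80 min is twice the time of that run's last reading, 40.0 min, so this reckoning keeps its assumption that Sunday's flask comes close to its budget, but the readings do not test it.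

Monday's budget exceeds the 2.90 taken up in the south run by 40.0 min, so Monday's should end like that run, near 86.8%.

The forecast names triple product for Sunday's and triple product for Monday's, at 52% and 85%, and says of Sunday's “so partner runs short”. On Sunday's it stands below this reckoning.

Sunday's flask gives triple product at 61.9%. Monday's flask gives triple product at 86.1%.

    starting material + partner → first product (k = 0.0180 /M/s)
    partner + first product → bis adduct (k = 0.0130 /M/s)
    partner + bis adduct → triple product (k = 0.0160 /M/s)
    partner + first product → over-reaction product (k = 0.00210 /M/s)

Sunday's lies 9.9 percentage points above the forecast, with 1.6% of its starting material and 0.34% of its partner left. A neighbour of Sunday's charged with 0.80 M of starting material has a budget of 0.625, below the one partner a starting material takes to react. So at least 37.5% of its starting material stays unreacted. At 80.0 min that neighbour holds 0% of its partner, and starting material leads at 51.8%, with first product at 36.0% and triple product at 1.97%.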